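Numbers refer to the compound list after the steps. Ring locants: in each ring C-1 carries the carboxyl carbon C-7, C-2 an OH and C-6 the CH3; ring A also has C-4 OH and C-5 OMe. The lower-case locants c1 to c8 are the carbons of the open octanoyl chain from which a ring is folded (c1 = ester carbonyl, c8 = methyl).

## Analysis of the target

The target (C25H22O11) is a tridepside: three benzene rings A, B and C joined head to tail by two aryl ester bonds, one from C-7 on C-1 of ring A to O-4 of ring B and one from C-7 on C-1 of ring B to O-4 of ring C, and ring C ends in a free salicylic-type acid. Rings B and C are 2-hydroxy-6-methyl-4-oxybenzoyl (orsellinate) units, while ring A is pentasubstituted (C-2 OH, C-4 OH, C-5 OMe, C-6 CH3) with hydrogen only at C-3. There is no stereocentre and no double-bond geometry, so the problem is regiochemical: seven oxygen substituents of one kind sit on three rings, and one must be methylated, two acylated and four left free. Each ester carbonyl is flanked by an ortho OH and an ortho CH3, which makes the acyl donors hindered, and their partners are weakly nucleophilic phenols. The sensitive groups are the aryl esters (cleaved by alkoxide, hydroxide or hot alcohols), the acid of ring C (decarboxylates on heating) and the para pair C-2 OH and C-5 OMe of ring A (a hydroquinone monoether that oxidants turn into a quinone). The feature the route is built on: in each ring, C-1 to C-6 with oxygen on C-2 and C-4 and CH3 on C-6 is the aldol fold of a 3,5,7-trioxooctanoyl chain (c2 = C-1, c7 = C-6, c1 = the depside carbonyl C-7). In ring A the extra oxygen on C-5 lies on chain carbon c6, which in the open chain is the central and most acidic carbon of a 1,3-diketone, the only position of its kind. The hardest part is ring A, with its contiguous CH3/OMe/OH array and its doubly ortho-substituted ester to ring B.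

## Retrosynthetic reasoning

**21 to 20.** The last bond cut is the benzylic C–O bond of the ester that masks the carboxyl group of ring C. Hydrogenolysis is neutral and leaves aryl esters, the aryl methyl ether and free phenols alone. The acid is masked from the start because a free salicylic-type acid would decarboxylate and compete as a nucleophile in the thermal steps.

**20 to 13 and 17 (key disconnection).** Two bonds of ring A are cut together: the depside bond C-7–O (to O-4 of ring B) and the ring bond C-1–C-6 (chain bond c2–c7). This unfolds ring A into the aryl 6-methoxy-3,5,7-trioxooctanoate 19. Cleaving its ester bond in turn leads to the acylketene 18 and the phenol 13, and 18 is stored as the dioxinone 17.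
- Ring A is cut rather than the ester bond alone because three difficulties disappear in the open chain. The C-5 OMe becomes an ordinary α-methoxy ketone carbon. The four phenol protecting groups of a preformed ring A are not needed, since its hydroxyls do not exist until after the ester is made. The hindered ester is formed at an unhindered sp carbon before its ortho neighbours are in place.
- The forward reaction has to achieve capture of 18 by one of three phenols of 13, then an aldol closure c2 to c7 in preference to the other cyclization modes of 19.

**17 to 15 and 16, and 15 to 7.** The C–O bond between c6 and the methoxy oxygen is cut, which leads to 16 and the diazo diketone 15 (metal-catalysed O–H insertion in the forward sense). The diazo group of 15 is then removed, giving 7 and the diazo donor 14. The site is chosen by the substrate: c6 is the methylene between the two ketones of 7 and its most acidic carbon. The oxygen that would be one of several similar ring positions on an arene is thus placed on the open chain at a position that has no rival, and the ring A chain is the ring B chain plus one functional group.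

**13 to 10 and 7.** The same two-bond disconnection is applied to ring B (its C-7–O bond to ring C and its C-1–C-6 bond), through the aryl triketo ester 12 and the acylketene 11. Here the transform is a convenience and not a necessity, but it means the one building block 7 serves rings A and B, and ring B needs no protecting group.

**10 to 8 and 9.** The O–CH2 bond of the benzyl ester is cut, giving the acid 8 and the benzyl donor 9. Ring C is the one ring that can be bought with exactly its substitution pattern, and its only change is the mask on the acid. Folding it from the chain would spend 7 without any gain.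

**7 to 4, and 4 to 1.** The bond c6–c7 of the chain is cut to the dianion 6 of 4 and the acetyl donor 5. Then 4 is cut to dienolate 3 of commercial 1 and the acid chloride 2. All carbon of rings A and B thus comes from 1 and from two-carbon acyl units.

## Alternatives that were turned down

**Alternative 1:** The textbook route cuts only the two ester C(=O)–O bonds and takes all three rings as preformed arenes.
- Forward key step: the ring A acid A1 (2,4-bis(benzyloxy)-5-methoxy-6-methylbenzoic acid) is esterified with the ring B 4-OH of 13 through a mixed anhydride or carbodiimide activation to give A2, and all benzyl groups are then removed by hydrogenolysis.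
- Why turned down: A1 is not available. It would have to be made from a simpler orsellinate by oxygenation of C-5, methylation of one of three phenolic oxygens, double benzylation and hydrolysis of a hindered ester, roughly seven steps for one fragment.
- Its activated carboxyl is flanked by OBn and CH3 and must acylate a weak phenol nucleophile, the least favourable combination for acyl transfer.
- Ring B needs the same protect, activate and deprotect cycle, so the count passes fifteen steps with five or more protecting-group operations. The route is reliable but uses nothing the structure offers.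

**Alternative 2:** Ring A is made by a Dötz benzannulation, cutting the ring bonds around C-2 and C-5.
- Forward key step: the but-2-ynoate ester A3 of 13 is heated with the chromium carbene complex A4, (CO)5Cr=C(OMe)C(OBn)=CH2. The carbene carbon becomes C-5 (OMe), a CO ligand becomes C-2 (OH), the alkyne carbons become C-1 and C-6, and the vinyl carbons become C-4 and C-3, giving the monobenzyl ether A5. The para relation of C-2 OH and C-5 OMe is what this reaction delivers.
- Why turned down: the alkyne of A3 is an electron-poor ynoate. Such alkynes insert sluggishly, and the regiochemistry is not secured, because CH3 and the ester differ little in size and the ester's polarization works against the sense needed.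
- A4 needs α-metalation of a benzyl enol ether, which competes with benzylic metalation.
- The product arene must be released from chromium by oxidation, which threatens the hydroquinone monoether of ring A.
- The ester bond still has to be made separately (in A3), chromium is used stoichiometrically, and no steps are saved.

**Alternative 3:** Ring A is carried as a saturated ring and aromatized late.
- Forward key step: a Michael–Claisen condensation of a β-keto ester with an α-methoxy enoate gives the cyclohexane-1,3-dione A6. Dehydrogenation (halogenation and elimination) gives the methyl ester A7 of the ring A acid, which is hydrolysed and benzylated to A1.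
- Why turned down: the sequence ends in A1 and so inherits the whole hindered-ester end game of alternative 1, with more steps in front of it.
- A6 can also aromatize without oxidant by eliminating its C-5 methoxy group with a ring hydrogen, which would give the ring without the C-5 oxygen. This redox-neutral path competes with the dehydrogenation.
- The α-methoxy group lowers the electrophilicity of the Michael acceptor.
- If the saturated ring were instead carried into the depside, the oxidants needed for aromatization would attack the electron-rich rings B and C.

Key step: step 7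

Remark on the chemistry: the target has no stereocentre. Compounds 17 and 19 contain one enolizable methine (the methoxy-bearing chain carbon) and are treated as racemic tautomer mixtures drawn in the keto form; this centre is lost on aromatization. Orsellinic acid 8 and the sulfonyl azide 14 are taken as commercial materials.

## Route

Step 1
Reactants: 1 2,2,6-trimethyl-4H-1,3-dioxin-4-one; 2 acetyl chloride
Product: 4 2,2-dimethyl-6-(2-oxopropyl)-4H-1,3-dioxin-4-one, via lithium dienolate 3 (not isolated)
Conditions: 1 (2 equiv), LiN(SiMe3)2 (2 equiv), THF, −78 °C; then 2 (1 equiv), −78 to −20 °C; 1 M HCl work-up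
Reagents that add atoms: none
Why: γ-Deprotonation of the vinylogous ester gives dienolate 3, which should be C-acylated at its exocyclic carbon by the acid chloride (crossed Claisen acylation). The second equivalent of 3 takes up the acidic proton of 4, and the 1 returned in this way is recovered.

Step 2
Reactants: 4 2,2-dimethyl-6-(2-oxopropyl)-4H-1,3-dioxin-4-one; 5 N-methoxy-N-methylacetamide
Product: 7 2,2-dimethyl-6-(2,4-dioxopentyl)-4H-1,3-dioxin-4-one, via dilithium dianion 6 (not isolated)
Conditions: LiN(i-Pr)2 (2.1 equiv), THF, −78 °C; then 5, −78 to 0 °C; 1 M HCl work-up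
Reagents that add atoms: none
Why: Double deprotonation gives dianion 6, which should react at its last-formed, more basic terminal carbon (γ-acylation of a 1,3-dicarbonyl dianion, Claisen type). The N-methoxy-N-methyl amide prevents over-addition because collapse to the ketone occurs only on acidic work-up.

Step 3
Reactants: 8 2,4-dihydroxy-6-methylbenzoic acid (orsellinic acid); 9 benzyl bromide
Product: 10 benzyl 2,4-dihydroxy-6-methylbenzoate
Conditions: 9 (1.05 equiv), KHCO3 (1.2 equiv), DMF, 23 °C
Reagents that add atoms: none
Why: Bicarbonate deprotonates only the carboxylic acid, and the carboxylate is O-alkylated by the benzylic bromide (SN2 esterification of a carboxylate). The phenols stay protonated and are not benzylated, and room temperature avoids decarboxylation of 8.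

Step 4
Reactants: 7 2,2-dimethyl-6-(2,4-dioxopentyl)-4H-1,3-dioxin-4-one; 10 benzyl 2,4-dihydroxy-6-methylbenzoate
Product: 13 benzyl 4-[(2,4-dihydroxy-6-methylbenzoyl)oxy]-2-hydroxy-6-methylbenzoate, via acylketene 11 (not isolated), via aryl triketo ester 12 (not isolated)
Conditions: 10 (3 equiv, 0.5 M), 7 added over 1 h, PhMe, 110 °C; then Et3N, CH2Cl2, 0 to 23 °C; 1 M HCl work-up; excess 10 recovered
Reagents that add atoms: none
Why: Retro-hetero-Diels–Alder cleavage of the dioxinone gives acylketene 11, which should be captured by the free C-4 OH of 10, since the C-2 OH is hydrogen-bonded to the ester carbonyl and flanked. The aryl triketo ester 12 then closes by aldol addition of c2 to the c7 ketone, dehydrates and enolizes to ring B (biomimetic cycloaromatization of a 3,5,7-triketo ester). The amine in an aprotic solvent offers no nucleophile that could cleave the new aryl ester.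

Step 5
Reactants: 7 2,2-dimethyl-6-(2,4-dioxopentyl)-4H-1,3-dioxin-4-one; 14 4-acetamidobenzenesulfonyl azide
Product: 15 6-(3-diazo-2,4-dioxopentyl)-2,2-dimethyl-4H-1,3-dioxin-4-one
Conditions: 14 (1.0 equiv), Et3N (1.1 equiv), MeCN, 0 °C, short reaction time; pH 7 buffer work-up
Reagents that add atoms: none
Why: Regitz diazo transfer: the amine deprotonates the most acidic carbon of 7, the c6 methylene between the two ketones, and this enolate takes over the two terminal nitrogens of the sulfonyl azide. The c4 methylene is far less acidic and should stay untouched, and the diketone enolate lowers the electrophilicity of c7, which holds back aldol closure of the chain while the transfer takes place.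

Step 6
Reactants: 15 6-(3-diazo-2,4-dioxopentyl)-2,2-dimethyl-4H-1,3-dioxin-4-one; 16 methanol
Product: 17 6-(3-methoxy-2,4-dioxopentyl)-2,2-dimethyl-4H-1,3-dioxin-4-one
Conditions: Rh2(OAc)4 (1 mol %), 16 (5 equiv), ClCH2CH2Cl, 60 °C
Reagents that add atoms: none
Why: Dirhodium-catalysed loss of N2 from the diazo diketone gives a rhodium carbenoid at c6, which inserts into the O–H bond of methanol (carbenoid O–H insertion) and leaves the α-methoxy-1,3-diketone after tautomerization. The temperature lies well below that at which the dioxinone ring opens, and the medium holds no nitrile or ketone that could trap the carbenoid.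

Step 7
Reactants: 17 6-(3-methoxy-2,4-dioxopentyl)-2,2-dimethyl-4H-1,3-dioxin-4-one; 13 benzyl 4-[(2,4-dihydroxy-6-methylbenzoyl)oxy]-2-hydroxy-6-methylbenzoate
Product: 20 benzyl 4-({4-[(2,4-dihydroxy-5-methoxy-6-methylbenzoyl)oxy]-2-hydroxy-6-methylbenzoyl}oxy)-2-hydroxy-6-methylbenzoate, via methoxy acylketene 18 (not isolated), via aryl methoxy triketo ester 19 (not isolated)
Conditions: 13 (0.3 M), 17 (1.5 equiv, in portions), PhMe, 105 °C, short heating; then Et3N (3 equiv), CH2Cl2, 0 to 23 °C; 1 M HCl work-up
Reagents that add atoms: none
Why: On heating, 17 undergoes retro-hetero-Diels–Alder cleavage of the dioxinone ring to acylketene 18, whose sp carbon c1 is attacked by the only non-chelated phenol of 13, the C-4 OH of ring B, through a six-membered pseudopericyclic transition state, so the depside bond of 19 forms before the two ortho substituents that would hinder it exist. The amine base then enolizes c2 of 19, the methylene between the aryl ester and the c3 ketone, and this carbon adds to the c7 acetyl carbonyl in a 6-(enolendo)-exo-trig aldol closure that makes the C-1–C-6 bond of ring A; E1cB dehydration and enolization of c3 and c5 aromatize the ring and leave the c6 methoxy group as the C-5 OMe of 20. The closest known reaction type is the thermolysis of diketo-dioxinones with hydroxyl nucleophiles followed by base-mediated cycloaromatization of the 3,5,7-triketo esters to 2,4-dihydroxy-6-alkylbenzoates, together with the capture of acylketenes by phenols to give aryl β-keto esters. No stereocentre is formed, and the labile c6 methine of 19 disappears on aromatization. Site selectivity among the three phenols of 13 rests on the intramolecular hydrogen bonds and ortho flanking that deactivate both C-2 hydroxyls. The cyclization mode is secured by the substrate: c6 carries the methoxy group, so a Claisen-type attack of c6 on c1 would create a quaternary centre that cannot aromatize, while the α-methoxy group raises the electrophilicity of c7; the aprotic medium with a non-nucleophilic amine keeps both depside bonds intact. Intramolecular capture of 18 by its own enol is held back by keeping 13 concentrated and 17 in excess.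

Step 8
Reactants: 20 benzyl 4-({4-[(2,4-dihydroxy-5-methoxy-6-methylbenzoyl)oxy]-2-hydroxy-6-methylbenzoyl}oxy)-2-hydroxy-6-methylbenzoate
Product: 21 4-({4-[(2,4-dihydroxy-5-methoxy-6-methylbenzoyl)oxy]-2-hydroxy-6-methylbenzoyl}oxy)-2-hydroxy-6-methylbenzoic acid
Conditions: H2 (1 atm), Pd/C (10% palladium on carbon), EtOAc/THF, 23 °C
Reagents that add atoms: none
Why: Hydrogenolysis of the benzyl ester should leave the aryl esters, the aryl methyl ether and the phenols untouched. The neutral, alcohol-free medium at room temperature avoids depside alcoholysis and decarboxylation of the liberated acid.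

## Compound list

1 | 2,2,6-trimethyl-4H-1,3-dioxin-4-one | CC1=CC(=O)OC(C)(C)O1 | starting material
2 | acetyl chloride | CC(=O)Cl | starting material
3 | lithium 2,2-dimethyl-6-methylidene-6H-1,3-dioxin-4-olate (lithium dienolate of 1) | C=C1C=C([O-])OC(C)(C)O1.[Li+] | intermediate
4 | 2,2-dimethyl-6-(2-oxopropyl)-4H-1,3-dioxin-4-one | CC(=O)CC1=CC(=O)OC(C)(C)O1 | intermediate
5 | N-methoxy-N-methylacetamide | CC(=O)N(C)OC | starting material
6 | dilithium dianion of 4 | C=C([O-])C=C1C=C([O-])OC(C)(C)O1.[Li+].[Li+] | intermediate
7 | 2,2-dimethyl-6-(2,4-dioxopentyl)-4H-1,3-dioxin-4-one | CC(=O)CC(=O)CC1=CC(=O)OC(C)(C)O1 | intermediate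
8 | 2,4-dihydroxy-6-methylbenzoic acid (orsellinic acid) | Cc1cc(O)cc(O)c1C(=O)O | starting material
9 | benzyl bromide | BrCc1ccccc1 | starting material
10 | benzyl 2,4-dihydroxy-6-methylbenzoate | Cc1cc(O)cc(O)c1C(=O)OCc1ccccc1 | intermediate
11 | 3,5,7-trioxooct-1-en-1-one (acylketene) | CC(=O)CC(=O)CC(=O)C=C=O | intermediate
12 | benzyl 2-hydroxy-6-methyl-4-[(3,5,7-trioxooctanoyl)oxy]benzoate | CC(=O)CC(=O)CC(=O)CC(=O)Oc1cc(C)c(C(=O)OCc2ccccc2)c(O)c1 | intermediate
13 | benzyl 4-[(2,4-dihydroxy-6-methylbenzoyl)oxy]-2-hydroxy-6-methylbenzoate | Cc1cc(O)cc(O)c1C(=O)Oc1cc(C)c(C(=O)OCc2ccccc2)c(O)c1 | intermediate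
14 | 4-acetamidobenzenesulfonyl azide | CC(=O)Nc1ccc(S(=O)(=O)N=[N+]=[N-])cc1 | starting material
15 | 6-(3-diazo-2,4-dioxopentyl)-2,2-dimethyl-4H-1,3-dioxin-4-one | CC(=O)C(=[N+]=[N-])C(=O)CC1=CC(=O)OC(C)(C)O1 | intermediate
16 | methanol | CO | starting material
17 | 6-(3-methoxy-2,4-dioxopentyl)-2,2-dimethyl-4H-1,3-dioxin-4-one (racemic, enolizable) | CC(=O)C(OC)C(=O)CC1=CC(=O)OC(C)(C)O1 | intermediate
18 | 6-methoxy-3,5,7-trioxooct-1-en-1-one (acylketene) | CC(=O)C(OC)C(=O)CC(=O)C=C=O | intermediate
19 | benzyl 2-hydroxy-4-({2-hydroxy-4-[(6-methoxy-3,5,7-trioxooctanoyl)oxy]-6-methylbenzoyl}oxy)-6-methylbenzoate (racemic, enolizable) | CC(=O)C(OC)C(=O)CC(=O)CC(=O)Oc1cc(C)c(C(=O)Oc2cc(C)c(C(=O)OCc3ccccc3)c(O)c2)c(O)c1 | intermediate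
20 | benzyl 4-({4-[(2,4-dihydroxy-5-methoxy-6-methylbenzoyl)oxy]-2-hydroxy-6-methylbenzoyl}oxy)-2-hydroxy-6-methylbenzoate | COc1c(O)cc(O)c(C(=O)Oc2cc(C)c(C(=O)Oc3cc(C)c(C(=O)OCc4ccccc4)c(O)c3)c(O)c2)c1C | intermediate
21 | 4-({4-[(2,4-dihydroxy-5-methoxy-6-methylbenzoyl)oxy]-2-hydroxy-6-methylbenzoyl}oxy)-2-hydroxy-6-methylbenzoic acid (CNP0327242.0) | COc1c(O)cc(O)c(C(=O)Oc2cc(C)c(C(=O)Oc3cc(C)c(C(=O)O)c(O)c3)c(O)c2)c1C | target

## Step count and risk

Total step count: 8. Longest linear sequence: 6 steps (steps 1, 2, 5, 6, 7, 8). Step 3 gives 10, step 4 joins 7 and 10 to 13, and 13 enters at step 7.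

Least certain steps:

**Step 7 (key step).** Three processes can divert it.
- The capture of 18 by the phenol is bimolecular and reversible at the reaction temperature. The acylketene can therefore drain into an intramolecular capture by its own enol oxygen, a six-membered oxa-cyclization to a pyranone.
- The open chain 19 may cyclize in the wrong mode, by lactonization with expulsion of the phenol, because an aryl ester is a good leaving group.
- A chelated C-2 hydroxyl may be acylated.

Fallback: ring formation is separated from ester formation, still starting from 17. Treating 17 with Et3N in CH2Cl2 without prior heating should cyclize the intact dioxinone (aldol of the dioxinone α-carbon onto the acetyl carbonyl, then dehydration) to the acetonide-protected ring A, 7-hydroxy-6-methoxy-2,2,5-trimethyl-4H-1,3-benzodioxin-4-one F1. Silylation (TBSCl, imidazole, DMF) gives 7-[(tert-butyldimethylsilyl)oxy]-6-methoxy-2,2,5-trimethyl-4H-1,3-benzodioxin-4-one F2. Irradiation of F2 (300 nm, CH2Cl2) with 13 generates an ortho-quinone ketene, which the ring B C-4 OH captures to give the silyl ether of 20, benzyl 4-({4-[(4-{[tert-butyl(dimethyl)silyl]oxy}-2-hydroxy-5-methoxy-6-methylbenzoyl)oxy]-2-hydroxy-6-methylbenzoyl}oxy)-2-hydroxy-6-methylbenzoate F3. HF·pyridine in THF then returns the route to 20.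

**Step 5.** The diazo transfer may lose the race against ring closure. The amine that forms the diketone enolate is also able to close the intact dioxinone chain of 7 by aldol cyclization and aromatization, and a second transfer at the c4 methylene is conceivable if the azide is in excess.

Fallback: the methoxy group is brought in with a two-carbon unit and is not placed on 7. From 1, the lithium dienolate 3 (formed as in step 1) is C-acylated with methoxyacetyl chloride at −78 °C to give 6-(3-methoxy-2-oxopropyl)-2,2-dimethyl-4H-1,3-dioxin-4-one F4. Double deprotonation (LiN(i-Pr)2, 2.1 equiv, THF, −78 °C) gives its dilithium dianion F5, whose methoxy-bearing terminal carbon is acetylated by 5. Acidic work-up returns the route to 17, so that step 6 is bypassed as well.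

**Step 6.** The carbenoid may be diverted from methanol. A carbonyl oxygen of the chain can add to it (carbonyl ylide formation), the acyl group can migrate on warming (Wolff rearrangement), and traces of water can insert in place of methanol. An acceptor/acceptor diazo compound also needs warming, which narrows the margin below dioxinone cleavage.

Fallback: the methoxy group is placed without a carbene. From 7, oxidative α-methoxylation of the 1,3-diketone with a trivalent iodine reagent (iodosylbenzene, BF3·OEt2, MeOH, −20 to 0 °C) should attack the enol at c6 and let methanol displace the iodine. This gives 17 directly and bypasses 15.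

**Step 4.** The same processes as in step 7 apply, and the wrong cyclization mode is more serious here. In 12 the carbon c6 is an unsubstituted, highly acidic methylene, and its Claisen-type attack on the aryl ester carbonyl would expel 10 and lead to an aromatizable acylphloroglucinol.

Fallback: from 7, Et3N-mediated cycloaromatization of the intact dioxinone should give 7-hydroxy-2,2,5-trimethyl-4H-1,3-benzodioxin-4-one F6. Silylation gives 7-[(tert-butyldimethylsilyl)oxy]-2,2,5-trimethyl-4H-1,3-benzodioxin-4-one F7. Photolysis of F7 (300 nm) with excess 10 gives benzyl 4-[(4-{[tert-butyl(dimethyl)silyl]oxy}-2-hydroxy-6-methylbenzoyl)oxy]-2-hydroxy-6-methylbenzoate F8, and HF·pyridine returns the route to 13.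

## Further compounds

F1 | step 7 | 7-hydroxy-6-methoxy-2,2,5-trimethyl-4H-1,3-benzodioxin-4-one | COc1c(O)cc2OC(C)(C)OC(=O)c2c1C
F2 | step 7 | 7-[(tert-butyldimethylsilyl)oxy]-6-methoxy-2,2,5-trimethyl-4H-1,3-benzodioxin-4-one | COc1c(O[Si](C)(C)C(C)(C)C)cc2OC(C)(C)OC(=O)c2c1C
F3 | step 7 | benzyl 4-({4-[(4-{[tert-butyl(dimethyl)silyl]oxy}-2-hydroxy-5-methoxy-6-methylbenzoyl)oxy]-2-hydroxy-6-methylbenzoyl}oxy)-2-hydroxy-6-methylbenzoate | COc1c(O[Si](C)(C)C(C)(C)C)cc(O)c(C(=O)Oc2cc(C)c(C(=O)Oc3cc(C)c(C(=O)OCc4ccccc4)c(O)c3)c(O)c2)c1C
F4 | step 5 | 6-(3-methoxy-2-oxopropyl)-2,2-dimethyl-4H-1,3-dioxin-4-one | COCC(=O)CC1=CC(=O)OC(C)(C)O1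
F5 | step 5 | dilithium dianion of F4 | COC=C([O-])C=C1C=C([O-])OC(C)(C)O1.[Li+].[Li+]
F0 | step 6 | none | none
F6 | step 4 | 7-hydroxy-2,2,5-trimethyl-4H-1,3-benzodioxin-4-one | Cc1cc(O)cc2OC(C)(C)OC(=O)c12
F7 | step 4 | 7-[(tert-butyldimethylsilyl)oxy]-2,2,5-trimethyl-4H-1,3-benzodioxin-4-one | Cc1cc(O[Si](C)(C)C(C)(C)C)cc2OC(C)(C)OC(=O)c12
F8 | step 4 | benzyl 4-[(4-{[tert-butyl(dimethyl)silyl]oxy}-2-hydroxy-6-methylbenzoyl)oxy]-2-hydroxy-6-methylbenzoate | Cc1cc(O[Si](C)(C)C(C)(C)C)cc(O)c1C(=O)Oc1cc(C)c(C(=O)OCc2ccccc2)c(O)c1
A1 | alternative 1 | 2,4-bis(benzyloxy)-5-methoxy-6-methylbenzoic acid | COc1c(OCc2ccccc2)cc(OCc2ccccc2)c(C(=O)O)c1C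
A2 | alternative 1 | benzyl 4-({4-[(2,4-bis(benzyloxy)-5-methoxy-6-methylbenzoyl)oxy]-2-hydroxy-6-methylbenzoyl}oxy)-2-hydroxy-6-methylbenzoate | COc1c(OCc2ccccc2)cc(OCc2ccccc2)c(C(=O)Oc2cc(C)c(C(=O)Oc3cc(C)c(C(=O)OCc4ccccc4)c(O)c3)c(O)c2)c1C
A3 | alternative 2 | benzyl 4-{[4-(but-2-ynoyloxy)-2-hydroxy-6-methylbenzoyl]oxy}-2-hydroxy-6-methylbenzoate | CC#CC(=O)Oc1cc(C)c(C(=O)Oc2cc(C)c(C(=O)OCc3ccccc3)c(O)c2)c(O)c1
A4 | alternative 2 | pentacarbonyl{[1-(benzyloxy)ethenyl](methoxy)methylidene}chromium, (CO)5Cr=C(OMe)C(OBn)=CH2 | COC(C(=C)OCc1ccccc1)=[Cr](=C=O)(=C=O)(=C=O)(=C=O)=C=O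
A5 | alternative 2 | benzyl 4-({4-[(4-(benzyloxy)-2-hydroxy-5-methoxy-6-methylbenzoyl)oxy]-2-hydroxy-6-methylbenzoyl}oxy)-2-hydroxy-6-methylbenzoate | COc1c(OCc2ccccc2)cc(O)c(C(=O)Oc2cc(C)c(C(=O)Oc3cc(C)c(C(=O)OCc4ccccc4)c(O)c3)c(O)c2)c1C
A6 | alternative 3 | methyl 5-methoxy-6-methyl-2,4-dioxocyclohexane-1-carboxylate (diastereomer mixture) | COC1C(C)C(C(=O)OC)C(=O)CC1=O
A7 | alternative 3 | methyl 2,4-dihydroxy-5-methoxy-6-methylbenzoate | COc1c(O)cc(O)c(C(=O)OC)c1C
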